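The target is procyanidin B3 3,3'-di-O-gallate, two catechin gallates joined C4→C8'. The route rests on disconnecting C4–C4a of the upper unit. C4, the crowded methine bonded to C4a (ring A), C8' (ring D) and C3 and ringed by four ortho oxygens, is taken back to an sp carbon: a C3≡C4 alkyne already carrying ring D and tethered to ring A through the O1–C2 aryl ether. One gold-catalysed 6-endo-dig hydroarylation then forms C4–C4a and closes ring C as a 4-aryl-2H-chromene; syn hydroboration later sets C3 and C4. The precursor is a fully benzylated 3,5-dioxygenated aryl propargyl ether whose alkyne terminus bears the catechin unit with its 3-hydroxyl left free.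

Key step: step 6

Assumption: in step 4 the (R,R)-Ph-pybox ligand is taken to deliver the (S)-configured aryl propargyl ether; if the sense of induction proves opposite, the (S,S)-ligand is used with nothing else changed.

Design note: the lower-unit 3-hydroxyl is carried free (not as its gallate) through steps 5–7. No ester then meets borane, and both gallates go on in one operation in step 8.

Stereochemical note: the upper-unit C2 keeps one spatial arrangement from step 4 to the target. Its descriptor alternates (S, R, S, then R) only because the CIP rank of its neighbours changes.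

Step 1
Reactants: 1 (+)-catechin; 2 benzyl bromide
Product: 3 5,7,3',4'-tetra-O-benzyl-(+)-catechin [(2R,3S)-5,7-bis(benzyloxy)-2-[3,4-bis(benzyloxy)phenyl]chroman-3-ol]
Conditions: BnBr (4.4 equiv), K2CO3, DMF, 0 °C to rt, argon
Reagents that add atoms: benzyl bromide, BrCc1ccccc1
Why: Williamson etherification, in which K2CO3 deprotonates only the four phenols for SN2 benzylation while the aliphatic 3-OH stays free and C2 and C3 are untouched under these mild conditions.

Step 2
Reactants: 3 5,7,3',4'-tetra-O-benzyl-(+)-catechin; 4 N-iodosuccinimide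
Product: 5 8-iodo-5,7,3',4'-tetra-O-benzyl-(+)-catechin [(2R,3S)-5,7-bis(benzyloxy)-2-[3,4-bis(benzyloxy)phenyl]-8-iodochroman-3-ol]
Conditions: NIS (1.05 equiv), CH2Cl2, −20 °C to 0 °C, dark
Reagents that add atoms: N-iodosuccinimide, O=C1CCC(=O)N1I
Why: Electrophilic aromatic iodination, in which the phloroglucinol-type ring A reacts far ahead of ring B and C8 is expected to be preferred over C6, as in the well-established C8-selective NBS bromination of this same benzyl ether, with one equivalent of NIS at low temperature limiting di-iodination.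

Step 3
Reactants: 6 3,4-bis(benzyloxy)benzaldehyde; 7 ethynylmagnesium bromide; 8 di-tert-butyl dicarbonate
Product: 10 rac-1-[3,4-bis(benzyloxy)phenyl]prop-2-yn-1-yl tert-butyl carbonate, via bromomagnesium propargylic alkoxide 9 (not isolated)
Conditions: HC≡CMgBr (1.1 equiv), THF, 0 °C; then Boc2O (1.3 equiv), 0 °C to rt; H2O work-up
Reagents that add atoms: ethynylmagnesium bromide, C#C[Mg]Br; di-tert-butyl dicarbonate, CC(C)(C)OC(=O)OC(=O)OC(C)(C)C
Why: Grignard 1,2-addition of the acetylide to the aldehyde followed by O-acylation of the magnesium alkoxide by Boc2O in the same flask; the racemate suffices because step 4 is enantioconvergent.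

Step 4
Reactants: 10 rac-1-[3,4-bis(benzyloxy)phenyl]prop-2-yn-1-yl tert-butyl carbonate; 11 3,5-bis(benzyloxy)phenol
Product: 12 (S)-4-{1-[3,5-bis(benzyloxy)phenoxy]prop-2-yn-1-yl}-1,2-bis(benzyloxy)benzene
Conditions: (CuOTf)2·C6H6 (2.5 mol %), (R,R)-Ph-pybox (6 mol %), iPr2NEt (20 mol %), CH2Cl2, −20 °C
Reagents that add atoms: 3,5-bis(benzyloxy)phenol, Oc1cc(OCc2ccccc2)cc(OCc2ccccc2)c1
Why: Copper-catalysed enantioselective propargylic etherification, in which the copper acetylide of 10 loses tert-butyl carbonate to give a copper allenylidene common to both enantiomers of 10 and the phenoxide of 11 adds through oxygen to the γ-carbon on the face left open by the pybox ligand, which sets the future C2 as (S).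

Step 5
Reactants: 12 (S)-aryl propargyl ether; 5 8-iodo-5,7,3',4'-tetra-O-benzyl-(+)-catechin
Product: 13 (2R,3S)-5,7-bis(benzyloxy)-2-[3,4-bis(benzyloxy)phenyl]-8-{(3R)-3-[3,4-bis(benzyloxy)phenyl]-3-[3,5-bis(benzyloxy)phenoxy]prop-1-yn-1-yl}chroman-3-ol (key-step precursor)
Conditions: Pd(PPh3)2Cl2 (5 mol %), CuI (10 mol %), iPr2NH/THF (1:3), degassed, 50 °C, slow addition of 12
Reagents that add atoms: compound 5, O[C@H]1Cc2c(OCc3ccccc3)cc(OCc3ccccc3)c(I)c2O[C@@H]1c1ccc(OCc2ccccc2)c(OCc2ccccc2)c1
Why: Sonogashira coupling, in which zerovalent palladium inserts into the C8–I bond and the copper acetylide of 12 transmetalates, so the future C4–C8' bond is made as an unhindered sp–sp2 link while the propargylic centre is not involved (its descriptor becomes R only because the arylalkynyl group now outranks ring B).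

Step 6
Reactants: 13 key-step precursor
Product: 14 (2R,3S)-5,7-bis(benzyloxy)-2-[3,4-bis(benzyloxy)phenyl]-8-{(2S)-5,7-bis(benzyloxy)-2-[3,4-bis(benzyloxy)phenyl]-2H-chromen-4-yl}chroman-3-ol (key-step product)
Conditions: Ph3PAuNTf2 (5 mol %), CH2Cl2 (0.02 M), 4 Å MS, 0 °C to rt, dark
Reagents that add atoms: none
Why: Cationic monovalent gold binds the C3≡C4 alkyne, the 2,4,6-trioxygenated ring D stabilises positive charge at C4, and an ortho carbon of the 3,5-bis(benzyloxy)phenoxy ring (ring A) attacks C4 anti to gold; rearomatisation and protodeauration of the C3 vinylgold then release the chromene and the catalyst. The closest known reaction type is the gold- or platinum-catalysed cycloisomerisation (intramolecular hydroarylation) of aryl propargyl ethers to 2H-chromenes. Ring C closes in the 6-endo-dig mode by a Friedel–Crafts-type attack on the π-activated alkyne. No stereocentre is formed: C4 becomes sp2, and C2 is a spectator whose configuration from step 4 is kept because the neutral, silver-free catalyst at or below room temperature does not ionise the C2–O1 bond. The selectivity needed is C-attack at C4 over 5-exo attack at C3 and over attack by the ring D ether oxygens; the substrate secures it because ring D polarises the alkyne towards C4, the ring D oxygens can reach only the electron-poor C3 (5-endo, reversible oxonium formation), and the two ortho carbons of ring A are equivalent. The free lower-unit hydroxyl cannot reach the alkyne and is tolerated by the catalyst.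

Step 7
Reactants: 14 key-step product; 15 borane–dimethyl sulfide; 16 sodium perborate (as tetrahydrate)
Product: 18 octa-O-benzyl procyanidin B3 (upper unit 2R,3S,4S; lower unit 2R,3S; both 3-hydroxyls free), via C3-alkylborane O-borinate 17 (not isolated)
Conditions: BH3·SMe2 (4 equiv), THF, 0 °C to rt; then NaBO3·4H2O, THF/H2O, rt
Reagents that add atoms: sodium perborate, [Na+].[O-]OB=O (the C3 oxygen); borane–dimethyl sulfide, C[S+](C)[BH3-] (boron of 17 only, hydrogen at C4)
Why: Hydroboration–oxidation, in which BH3 adds syn across C3=C4 from the face opposite the C2 aryl group with boron on the less substituted C3 and hydride on the diaryl-substituted C4, and oxidation with retention converts C–B into C–OH, which sets C3 (S) and C4 (S) as 2,3-trans-3,4-trans; the lower hydroxyl is masked only transiently as a borinate and the near-neutral perborate work-up guards against β-elimination of the C3 borane towards O1.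

Step 8
Reactants: 18 octa-O-benzyl procyanidin B3; 19 3,4,5-tris(benzyloxy)benzoic acid
Product: 20 tetradeca-O-benzyl procyanidin B3 3,3'-di-O-gallate
Conditions: 19 (3 equiv), DCC (3 equiv), DMAP (0.5 equiv), CH2Cl2, rt
Reagents that add atoms: 3,4,5-tris(benzyloxy)benzoic acid, OC(=O)c1cc(OCc2ccccc2)c(OCc2ccccc2)c(OCc2ccccc2)c1
Why: Steglich esterification acylates both secondary 3-hydroxyls in one operation, a standard way to galloylate benzylated flavan-3-ols and their dimers, and no stereocentre takes part.

Step 9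
Reactants: 20 tetradeca-O-benzyl procyanidin B3 3,3'-di-O-gallate
Product: 21 procyanidin B3 3,3'-di-O-gallate (target, CNP0281991.3)
Conditions: H2 (1 atm), Pd(OH)2/C, THF/MeOH/H2O, rt
Reagents that add atoms: none
Why: Catalytic hydrogenolysis should cleave all fourteen benzyl ethers to toluene while the gallate esters, the C4–C8' bond and the ring C2–O1 ethers are expected to survive neutral Pd(OH)2/C conditions, as is usual for benzylated flavan-3-ol gallates.

Compound list
1 | (+)-catechin | O[C@H]1Cc2c(O)cc(O)cc2O[C@@H]1c1ccc(O)c(O)c1 | starting material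
2 | benzyl bromide | BrCc1ccccc1 | starting material
3 | 5,7,3',4'-tetra-O-benzyl-(+)-catechin (2R,3S) | O[C@H]1Cc2c(OCc3ccccc3)cc(OCc3ccccc3)cc2O[C@@H]1c1ccc(OCc2ccccc2)c(OCc2ccccc2)c1 | intermediate
4 | N-iodosuccinimide | O=C1CCC(=O)N1I | starting material
5 | 8-iodo-5,7,3',4'-tetra-O-benzyl-(+)-catechin (2R,3S) | O[C@H]1Cc2c(OCc3ccccc3)cc(OCc3ccccc3)c(I)c2O[C@@H]1c1ccc(OCc2ccccc2)c(OCc2ccccc2)c1 | intermediate
6 | 3,4-bis(benzyloxy)benzaldehyde | O=Cc1ccc(OCc2ccccc2)c(OCc2ccccc2)c1 | starting material
7 | ethynylmagnesium bromide | C#C[Mg]Br | starting material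
8 | di-tert-butyl dicarbonate | CC(C)(C)OC(=O)OC(=O)OC(C)(C)C | starting material
9 | bromomagnesium 1-[3,4-bis(benzyloxy)phenyl]prop-2-yn-1-olate (racemic, not isolated) | C#CC(O[Mg]Br)c1ccc(OCc2ccccc2)c(OCc2ccccc2)c1 | intermediate
10 | rac-1-[3,4-bis(benzyloxy)phenyl]prop-2-yn-1-yl tert-butyl carbonate | C#CC(OC(=O)OC(C)(C)C)c1ccc(OCc2ccccc2)c(OCc2ccccc2)c1 | intermediate
11 | 3,5-bis(benzyloxy)phenol | Oc1cc(OCc2ccccc2)cc(OCc2ccccc2)c1 | starting material
12 | (S)-4-{1-[3,5-bis(benzyloxy)phenoxy]prop-2-yn-1-yl}-1,2-bis(benzyloxy)benzene | C#C[C@H](Oc1cc(OCc2ccccc2)cc(OCc2ccccc2)c1)c1ccc(OCc2ccccc2)c(OCc2ccccc2)c1 | intermediate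
13 | key-step precursor: 8-alkynylated tetra-O-benzylcatechin (2R,3S) bearing the (R)-configured 3,5-bis(benzyloxy)phenyl propargyl ether | O[C@H]1Cc2c(OCc3ccccc3)cc(OCc3ccccc3)c(C#C[C@H](Oc3cc(OCc4ccccc4)cc(OCc4ccccc4)c3)c3ccc(OCc4ccccc4)c(OCc4ccccc4)c3)c2O[C@@H]1c1ccc(OCc2ccccc2)c(OCc2ccccc2)c1 | intermediate
14 | key-step product: (2S)-5,7-bis(benzyloxy)-2-[3,4-bis(benzyloxy)phenyl]-4-(lower unit)-2H-chromene, lower unit = tetra-O-benzylcatechin-8-yl (2R,3S) | O[C@H]1Cc2c(OCc3ccccc3)cc(OCc3ccccc3)c(C3=C[C@@H](c4ccc(OCc5ccccc5)c(OCc5ccccc5)c4)Oc4cc(OCc5ccccc5)cc(OCc5ccccc5)c34)c2O[C@@H]1c1ccc(OCc2ccccc2)c(OCc2ccccc2)c1 | intermediate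
15 | borane–dimethyl sulfide | C[S+](C)[BH3-] | starting material
16 | sodium perborate (used as tetrahydrate) | [Na+].[O-]OB=O | starting material
17 | C3-dihydroboryl adduct of 14 (boron trans to both the C2 and C4 aryl groups), lower 3-O-BH2 borinate (not isolated) | B[C@H]1[C@H](c2c(OCc4ccccc4)cc(OCc4ccccc4)c3c2O[C@H](c2ccc(OCc4ccccc4)c(OCc4ccccc4)c2)[C@@H](OB)C3)c2c(OCc4ccccc4)cc(OCc4ccccc4)cc2O[C@@H]1c1ccc(OCc4ccccc4)c(OCc4ccccc4)c1 | intermediate
18 | octa-O-benzyl procyanidin B3 (upper 2R,3S,4S; lower 2R,3S) | O[C@H]1[C@H](c2c(OCc4ccccc4)cc(OCc4ccccc4)c3c2O[C@H](c2ccc(OCc4ccccc4)c(OCc4ccccc4)c2)[C@@H](O)C3)c2c(OCc4ccccc4)cc(OCc4ccccc4)cc2O[C@@H]1c1ccc(OCc4ccccc4)c(OCc4ccccc4)c1 | intermediate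
19 | 3,4,5-tris(benzyloxy)benzoic acid | OC(=O)c1cc(OCc2ccccc2)c(OCc2ccccc2)c(OCc2ccccc2)c1 | starting material
20 | tetradeca-O-benzyl procyanidin B3 3,3'-di-O-gallate | O=C(O[C@H]1[C@H](c2c(OCc4ccccc4)cc(OCc4ccccc4)c3c2O[C@H](c2ccc(OCc4ccccc4)c(OCc4ccccc4)c2)[C@@H](OC(=O)c2cc(OCc4ccccc4)c(OCc4ccccc4)c(OCc4ccccc4)c2)C3)c2c(OCc4ccccc4)cc(OCc4ccccc4)cc2O[C@@H]1c1ccc(OCc4ccccc4)c(OCc4ccccc4)c1)c1cc(OCc4ccccc4)c(OCc4ccccc4)c(OCc4ccccc4)c1 | intermediate
21 | procyanidin B3 3,3'-di-O-gallate (upper 2R,3S,4S; lower 2R,3S) | O=C(O[C@H]1[C@H](c2c(O)cc(O)c3c2O[C@H](c2ccc(O)c(O)c2)[C@@H](OC(=O)c2cc(O)c(O)c(O)c2)C3)c2c(O)cc(O)cc2O[C@@H]1c1ccc(O)c(O)c1)c1cc(O)c(O)c(O)c1 | target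

Total step count: 9. Longest linear sequence: 7 steps (compound 6 to 21 through steps 3–9; the catechin branch, steps 1–2, joins at step 5).

Steps most likely to fail

Step 6. The gold-activated alkyne may be intercepted by the 7'-benzyloxy oxygen of ring D (5-endo attack at C3 followed by benzyl transfer towards a benzofuran), or the C2–O1 bond may ionise with loss of the C2 configuration. The fallback gives up the alkyne and makes the interflavan bond by the established acid-catalysed flavan C4 cation coupling. It sets out from compound 3, which is oxidised at C4 with DDQ in CH2Cl2 in the presence of 2-ethoxyethanol to give 4-(2-ethoxyethoxy)-5,7,3',4'-tetra-O-benzylcatechin F1. F1 is then ionised with catalytic TMSOTf in CH2Cl2 at −78 °C in the presence of an excess of 3 (about 4 equiv, to suppress oligomers). C8 of 3 should add to the C4 cation trans to the 3-hydroxyl, and the detour comes back to the route at compound 18, bypassing step 7 as well.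

Step 4. The copper allenylidene may alkylate the phloroglucinol-type ring of 11 at carbon in competition with oxygen, and uncatalysed ionisation of the electron-rich carbonate may erode the enantioselectivity. The fallback separates the stereo-defining step from the ether formation. It sets out from compound 6, which undergoes enantioselective zinc alkynylation with trimethylsilylacetylene (Me2Zn, ProPhenol ligand antipode selected for the (S)-alcohol, toluene, 0 °C) to give (S)-1-[3,4-bis(benzyloxy)phenyl]-3-(trimethylsilyl)prop-2-yn-1-ol F2. A Mitsunobu reaction of F2 with 11 (PPh3, DIAD, toluene, −20 °C) should give, with inversion and exclusive O-alkylation, the (R)-configured silylated ether [(R)-3-[3,4-bis(benzyloxy)phenyl]-3-[3,5-bis(benzyloxy)phenoxy]prop-1-yn-1-yl]trimethylsilane F3. K2CO3 in MeOH removes the silyl group, and the detour comes back at compound 12.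

Step 5. Oxidative addition into the doubly ortho-oxygenated, electron-rich C8–I bond may be slow enough for copper-mediated oxidative dimerisation of 12 and protodeiodination of 5 to consume both fragments. The fallback replaces the copper acetylide by a zinc acetylide (Negishi alkynylation), which has no oxidative homocoupling path and transmetalates faster. It sets out from compound 12, which is converted in the flask with ZnBr2 and Et3N in THF into the bromozinc acetylide of 12 F4. F4 is coupled with 5 under Pd(PPh3)4 at rt to 50 °C, and the detour comes back at compound 13.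

Further compounds
F1 | step 6 | 4-(2-ethoxyethoxy)-5,7,3',4'-tetra-O-benzylcatechin (2R,3S; configuration at C4 left open, since it is lost on ionisation) | O[C@H]1C(OCCOCC)c2c(OCc3ccccc3)cc(OCc3ccccc3)cc2O[C@@H]1c1ccc(OCc2ccccc2)c(OCc2ccccc2)c1
F2 | step 4 | (S)-1-[3,4-bis(benzyloxy)phenyl]-3-(trimethylsilyl)prop-2-yn-1-ol | C[Si](C)(C)C#C[C@@H](O)c1ccc(OCc2ccccc2)c(OCc2ccccc2)c1
F3 | step 4 | [(R)-3-[3,4-bis(benzyloxy)phenyl]-3-[3,5-bis(benzyloxy)phenoxy]prop-1-yn-1-yl]trimethylsilane | C[Si](C)(C)C#C[C@H](Oc1cc(OCc2ccccc2)cc(OCc2ccccc2)c1)c1ccc(OCc2ccccc2)c(OCc2ccccc2)c1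
F4 | step 5 | bromozinc acetylide of 12 (configuration of 12 retained) | Br[Zn]C#C[C@H](Oc1cc(OCc2ccccc2)cc(OCc2ccccc2)c1)c1ccc(OCc2ccccc2)c(OCc2ccccc2)c1
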